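**Retrosynthetic overview**
- The target comes from global hydrogenolysis of a fully benzyl-protected (2R,3R)-flavan-3-yl vanillate; C3 is set by face-selective hydrogenation of a 2-aryl-2H-chromen-3-yl enol ester, under control of C2.
- The C2–aryl bond and the C2 stereocentre come from an enantioconvergent nickel-catalysed Suzuki-type arylation of a racemic 2-ethoxy-2H-chromen-3-yl ester with a ring B boronic acid.
- The acetal comes from DDQ oxidation (C2–H) of the enol vanillate of a 5,7-dioxygenated chroman-3-one; the acyl part is protected vanillic acid (catechol, MeI, CO2).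
- Ring C is the only ring that is built: gold-catalysed oxidative cyclisation of an aryl propargyl ether closes it (C4–C4a bond) before ring B is attached.
- Ring A comes from resorcinol by iridium-catalysed C–H borylation/oxidation; ring B and the vanilloyl ring come from catechol.

Assumption: the SMILES is read as the (2R,3R), 2,3-cis ester, i.e. the 3-O-vanillate of (−)-epicatechin. Bn = benzyl, MBn = 4-methylbenzyl.

**Ring A and ring C: chroman-3-one 7**

Step 1
Reactants: 1 resorcinol
Product: 2 1,3-bis[(4-methylbenzyl)oxy]benzene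
Conditions: 4-methylbenzyl bromide (2.2 equiv), K2CO3, DMF, 60 °C
Reagents that add atoms: 4-methylbenzyl bromide, Cc1ccc(CBr)cc1
Why: Williamson ether synthesis (SN2 of the phenoxide on a benzylic bromide); MBn is used on ring A because every C–H of its ring is ortho to a substituent and so stays inert in the sterically governed borylation of step 2, while it is still cleaved by hydrogenolysis like benzyl.

Step 2
Reactants: 2 1,3-bis[(4-methylbenzyl)oxy]benzene
Product: 4 3,5-bis[(4-methylbenzyl)oxy]phenol, via arylboronic acid pinacol ester 3 (not isolated)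
Conditions: [Ir(OMe)(cod)]2 (1.5 mol%), 4,4′-di-tert-butyl-2,2′-bipyridine (3 mol%), B2pin2 (1.0 equiv), THF, 80 °C; then KHSO5 (as 2KHSO5·KHSO4·K2SO4), acetone/H2O, rt
Reagents that add atoms: bis(pinacolato)diboron, CC1(C)OB(OC1(C)C)B1OC(C)(C)C(C)(C)O1 (boron of 3 only); potassium peroxymonosulfate, [K+].[O-]S(=O)(=O)OO (phenol oxygen of 4)
Why: Sterically controlled iridium-catalysed aromatic C–H borylation (C–H activation) takes place only at the C–H meta to both ether groups, and the C–B bond is then oxidised to C–O at the same carbon (one-pot borylation/oxidation).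

Step 3
Reactants: 4 3,5-bis[(4-methylbenzyl)oxy]phenol; 5 propargyl bromide
Product: 6 1,3-bis[(4-methylbenzyl)oxy]-5-(prop-2-yn-1-yloxy)benzene
Conditions: K2CO3, acetone, reflux
Reagents that add atoms: none
Why: Williamson etherification of the phenoxide with the reactive propargylic bromide (SN2).

Step 4
Reactants: 6 1,3-bis[(4-methylbenzyl)oxy]-5-(prop-2-yn-1-yloxy)benzene
Product: 7 5,7-bis[(4-methylbenzyl)oxy]chroman-3-one
Conditions: (Me4tBuXPhos)AuNTf2 (5 mol%), 3,5-dichloropyridine N-oxide (1.3 equiv), 1,2-dichloroethane, rt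
Reagents that add atoms: 3,5-dichloropyridine N-oxide, [O-][n+]1cc(Cl)cc(Cl)c1
Why: Gold-catalysed alkyne oxidation: monovalent gold activates the terminal alkyne, the N-oxide adds to the internal carbon and loses the pyridine to give an α-oxo gold carbene, which alkylates one of the two equivalent ortho carbons of the electron-rich ring (formal aryl C–H functionalisation) and closes ring C as the 3-ketone.

**Vanilloyl part: acid 14**

Step 5
Reactants: 8 catechol
Product: 9 guaiacol (2-methoxyphenol)
Conditions: MeI (1.0 equiv), catechol (3 equiv), K2CO3, acetone, reflux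
Reagents that add atoms: methyl iodide, CI
Why: Williamson mono-O-methylation, kept at the mono stage by the excess of catechol (unreacted catechol is washed out with water and the little veratrole is removed by base extraction).

Step 6
Reactants: 9 guaiacol
Product: 10 4-bromo-2-methoxyphenol
Conditions: N-bromosuccinimide (1.0 equiv), MeCN, 0 °C
Reagents that add atoms: N-bromosuccinimide, O=C1CCC(=O)N1Br
Why: Electrophilic aromatic bromination goes para to the free hydroxyl, the stronger directing group.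

Step 7
Reactants: 10 4-bromo-2-methoxyphenol
Product: 11 1-(benzyloxy)-4-bromo-2-methoxybenzene
Conditions: BnBr, K2CO3, DMF, rt
Reagents that add atoms: benzyl bromide, BrCc1ccccc1
Why: Williamson benzylation of the phenol (SN2).

Step 8
Reactants: 11 1-(benzyloxy)-4-bromo-2-methoxybenzene
Product: 14 4-(benzyloxy)-3-methoxybenzoic acid, via aryl Grignard reagent 12 (not isolated), via bromomagnesium carboxylate 13 (not isolated)
Conditions: Mg (turnings), THF, reflux; then CO2, −20 °C to rt; aqueous HCl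
Reagents that add atoms: magnesium, [Mg] (in 12 and 13 only); carbon dioxide, O=C=O
Why: Grignard formation from the aryl bromide followed by carboxylation with CO2 and acidic work-up.

**Ring B: boronic acid 19**

Step 9
Reactants: 8 catechol
Product: 15 1,2-bis(benzyloxy)benzene
Conditions: BnBr (2.2 equiv), K2CO3, DMF, 60 °C
Reagents that add atoms: benzyl bromide, BrCc1ccccc1
Why: Double Williamson benzylation (SN2).

Step 10
Reactants: 15 1,2-bis(benzyloxy)benzene
Product: 16 1,2-bis(benzyloxy)-4-bromobenzene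
Conditions: N-bromosuccinimide (1.0 equiv), MeCN, rt
Reagents that add atoms: N-bromosuccinimide, O=C1CCC(=O)N1Br
Why: Electrophilic aromatic bromination para to an alkoxy group (positions 4 and 5 are equivalent), stopped at the monobromide by stoichiometry.

Step 11
Reactants: 16 1,2-bis(benzyloxy)-4-bromobenzene
Product: 19 [3,4-bis(benzyloxy)phenyl]boronic acid, via aryllithium 17 (not isolated), via lithium aryl(triisopropoxy)borate 18 (not isolated)
Conditions: n-BuLi, THF, −78 °C; B(OiPr)3, −78 °C to rt; aqueous HCl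
Reagents that add atoms: n-butyllithium, [Li]CCCC (lithium of 17 and 18 only); triisopropyl borate, CC(C)OB(OC(C)C)OC(C)C; water, O
Why: Bromine–lithium exchange at −78 °C (faster than benzylic deprotonation), borate trapping and hydrolysis to the boronic acid.

**Assembly**

Step 12
Reactants: 14 4-(benzyloxy)-3-methoxybenzoic acid; 7 5,7-bis[(4-methylbenzyl)oxy]chroman-3-one
Product: 21 5,7-bis[(4-methylbenzyl)oxy]-2H-chromen-3-yl 4-(benzyloxy)-3-methoxybenzoate, via 4-(benzyloxy)-3-methoxybenzoyl chloride 20 (not isolated)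
Conditions: (COCl)2, DMF (cat.), CH2Cl2, 0 °C to rt, concentrate; then 7, Et3N, DMAP (10 mol%), CH2Cl2, 0 °C to rt
Reagents that add atoms: oxalyl chloride, O=C(Cl)C(=O)Cl (chlorine of 20 only)
Why: Acid chloride formation followed by DMAP-catalysed O-acylation of the ketone under soft enolisation, which takes the thermodynamically preferred enol toward the benzylic C4 (conjugated with ring A) and so gives the C3=C4 enol ester.

Step 13
Reactants: 21 5,7-bis[(4-methylbenzyl)oxy]-2H-chromen-3-yl 4-(benzyloxy)-3-methoxybenzoate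
Product: 22 rac-2-ethoxy-5,7-bis[(4-methylbenzyl)oxy]-2H-chromen-3-yl 4-(benzyloxy)-3-methoxybenzoate
Conditions: DDQ (1.05 equiv), EtOH (10 equiv), 4 Å molecular sieves, CH2Cl2, 0 °C; NaHCO3 quench; Et3N-deactivated silica
Reagents that add atoms: ethanol, CCO
Why: Oxidative C–H functionalisation: DDQ abstracts hydride from the allylic, α-oxy C2–H to give a benzopyrylium ion stabilised by the 5,7-ether groups, and ethanol traps it at C2 as the mixed acetal.

Step 14
Reactants: 22 rac-2-ethoxy-5,7-bis[(4-methylbenzyl)oxy]-2H-chromen-3-yl 4-(benzyloxy)-3-methoxybenzoate; 19 [3,4-bis(benzyloxy)phenyl]boronic acid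
Product: 23 (2R)-2-[3,4-bis(benzyloxy)phenyl]-5,7-bis[(4-methylbenzyl)oxy]-2H-chromen-3-yl 4-(benzyloxy)-3-methoxybenzoate
Conditions: Ni(cod)2 (10 mol%), TADDOL-derived P-phenylphosphonite (12 mol%, handedness selected for the (2R)-chromene), 19 (1.5 equiv), 1,4-dioxane/tert-amyl alcohol (4:1), 40 °C
Reagents that add atoms: none
Why: Proposed new method: the arylboronic acid acts as a Lewis acid that pulls ethoxide from the racemic acetal, zerovalent nickel bearing the chiral phosphonite adds to the resulting planar 3-acyloxy-5,7-dialkoxybenzopyrylium ion to give an η3-oxaallyl divalent nickel species, and boron-to-nickel aryl transfer (helped by the boron-bound ethoxide) followed by C–C reductive elimination at C2 (C4 is shielded by the peri 5-ether and would give a non-conjugated product) forms the C2–aryl bond, so that both acetal enantiomers converge on one product and the ligand alone sets (2R) (whichever of its two antipodes delivers this sense is used); the closest known reaction type is the nickel-catalysed Suzuki–Miyaura arylation of unsubstituted 2-ethoxy-2H-chromene acetals with arylboronic acids, which has not been shown on a 3-acyloxy, 5,7-dioxygenated acetal or used to set C2 of a flavan-3-ol.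

Step 15
Reactants: 23 (2R)-2-[3,4-bis(benzyloxy)phenyl]-5,7-bis[(4-methylbenzyl)oxy]-2H-chromen-3-yl 4-(benzyloxy)-3-methoxybenzoate
Product: 24 (2R,3R)-2-[3,4-bis(benzyloxy)phenyl]-5,7-bis[(4-methylbenzyl)oxy]-3,4-dihydro-2H-chromen-3-yl 4-(benzyloxy)-3-methoxybenzoate
Conditions: H2 (20 bar), [Rh(nbd)(dppb)]BF4 (5 mol%), CH2Cl2, rt
Reagents that add atoms: none
Why: Chelation-assisted homogeneous hydrogenation of the enol ester on cationic monovalent rhodium adds both hydrogens syn from the face opposite the C2 aryl group, so the new C3–H is trans to the aryl and the ester is 2,3-cis (3R); the homogeneous catalyst avoids double-bond migration through the allylic C2–H and leaves the benzyl ethers intact.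

Step 16
Reactants: 24 (2R,3R)-2-[3,4-bis(benzyloxy)phenyl]-5,7-bis[(4-methylbenzyl)oxy]-3,4-dihydro-2H-chromen-3-yl 4-(benzyloxy)-3-methoxybenzoate
Product: 25 (2R,3R)-2-(3,4-dihydroxyphenyl)-5,7-dihydroxy-3,4-dihydro-2H-chromen-3-yl 4-hydroxy-3-methoxybenzoate
Conditions: H2 (1 atm), Pd(OH)2/C, THF/MeOH (1:1), rt
Reagents that add atoms: none
Why: Neutral hydrogenolysis cleaves the three benzyl and two 4-methylbenzyl aryl ethers, while the non-benzylic C3 ester, the cyclic C2–O1 ether (which survives these conditions in the flavan-3-ol series) and both stereocentres are untouched.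

**Compound list**
1 | resorcinol | Oc1cccc(O)c1 | starting material
2 | 1,3-bis[(4-methylbenzyl)oxy]benzene | Cc1ccc(COc2cccc(OCc3ccc(C)cc3)c2)cc1 | intermediate
3 | 2-{3,5-bis[(4-methylbenzyl)oxy]phenyl}-4,4,5,5-tetramethyl-1,3,2-dioxaborolane | Cc1ccc(COc2cc(OCc3ccc(C)cc3)cc(B3OC(C)(C)C(C)(C)O3)c2)cc1 | intermediate (not isolated)
4 | 3,5-bis[(4-methylbenzyl)oxy]phenol | Cc1ccc(COc2cc(O)cc(OCc3ccc(C)cc3)c2)cc1 | intermediate
5 | propargyl bromide (3-bromoprop-1-yne) | C#CCBr | starting material
6 | 1,3-bis[(4-methylbenzyl)oxy]-5-(prop-2-yn-1-yloxy)benzene | C#CCOc1cc(OCc2ccc(C)cc2)cc(OCc2ccc(C)cc2)c1 | intermediate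
7 | 5,7-bis[(4-methylbenzyl)oxy]chroman-3-one | O=C1COc2cc(OCc3ccc(C)cc3)cc(OCc3ccc(C)cc3)c2C1 | intermediate
8 | catechol | Oc1ccccc1O | starting material
9 | guaiacol (2-methoxyphenol) | COc1ccccc1O | intermediate
10 | 4-bromo-2-methoxyphenol | COc1cc(Br)ccc1O | intermediate
11 | 1-(benzyloxy)-4-bromo-2-methoxybenzene | COc1cc(Br)ccc1OCc1ccccc1 | intermediate
12 | [4-(benzyloxy)-3-methoxyphenyl]magnesium bromide | COc1cc([Mg]Br)ccc1OCc1ccccc1 | intermediate (not isolated)
13 | bromomagnesium 4-(benzyloxy)-3-methoxybenzoate | COc1cc(C(=O)O[Mg]Br)ccc1OCc1ccccc1 | intermediate (not isolated)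
14 | 4-(benzyloxy)-3-methoxybenzoic acid | COc1cc(C(=O)O)ccc1OCc1ccccc1 | intermediate
15 | 1,2-bis(benzyloxy)benzene | c1ccc(COc2ccccc2OCc2ccccc2)cc1 | intermediate
16 | 1,2-bis(benzyloxy)-4-bromobenzene | Brc1ccc(OCc2ccccc2)c(OCc2ccccc2)c1 | intermediate
17 | [3,4-bis(benzyloxy)phenyl]lithium | [Li]c1ccc(OCc2ccccc2)c(OCc2ccccc2)c1 | intermediate (not isolated)
18 | lithium [3,4-bis(benzyloxy)phenyl]tri(propan-2-yloxy)borate | [Li+].CC(C)O[B-](OC(C)C)(OC(C)C)c1ccc(OCc2ccccc2)c(OCc2ccccc2)c1 | intermediate (not isolated)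
19 | [3,4-bis(benzyloxy)phenyl]boronic acid | OB(O)c1ccc(OCc2ccccc2)c(OCc2ccccc2)c1 | intermediate
20 | 4-(benzyloxy)-3-methoxybenzoyl chloride | COc1cc(C(=O)Cl)ccc1OCc1ccccc1 | intermediate (not isolated)
21 | 5,7-bis[(4-methylbenzyl)oxy]-2H-chromen-3-yl 4-(benzyloxy)-3-methoxybenzoate | COc1cc(C(=O)OC2=Cc3c(OCc4ccc(C)cc4)cc(OCc4ccc(C)cc4)cc3OC2)ccc1OCc1ccccc1 | intermediate
22 | rac-2-ethoxy-5,7-bis[(4-methylbenzyl)oxy]-2H-chromen-3-yl 4-(benzyloxy)-3-methoxybenzoate | CCOC1Oc2cc(OCc3ccc(C)cc3)cc(OCc3ccc(C)cc3)c2C=C1OC(=O)c1ccc(OCc2ccccc2)c(OC)c1 | intermediate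
23 | (2R)-2-[3,4-bis(benzyloxy)phenyl]-5,7-bis[(4-methylbenzyl)oxy]-2H-chromen-3-yl 4-(benzyloxy)-3-methoxybenzoate | COc1cc(C(=O)OC2=Cc3c(OCc4ccc(C)cc4)cc(OCc4ccc(C)cc4)cc3O[C@@H]2c2ccc(OCc3ccccc3)c(OCc3ccccc3)c2)ccc1OCc1ccccc1 | intermediate
24 | (2R,3R)-2-[3,4-bis(benzyloxy)phenyl]-5,7-bis[(4-methylbenzyl)oxy]-3,4-dihydro-2H-chromen-3-yl 4-(benzyloxy)-3-methoxybenzoate | COc1cc(C(=O)O[C@@H]2Cc3c(OCc4ccc(C)cc4)cc(OCc4ccc(C)cc4)cc3O[C@@H]2c2ccc(OCc3ccccc3)c(OCc3ccccc3)c2)ccc1OCc1ccccc1 | intermediate
25 | (2R,3R)-2-(3,4-dihydroxyphenyl)-5,7-dihydroxy-3,4-dihydro-2H-chromen-3-yl 4-hydroxy-3-methoxybenzoate, the 3-O-vanillate of (−)-epicatechin | COc1cc(C(=O)O[C@@H]2Cc3c(O)cc(O)cc3O[C@@H]2c2ccc(O)c(O)c2)ccc1O | target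

**Totals**
Total step count: 16.
Longest linear sequence: 9 steps (steps 1–4 then 12–16; equally steps 5–8 then 12–16). The ring B branch is 6 steps (9–11, 14–16).

**Steps most likely to fail, with fallbacks**

Step 14 (the proposed nickel-catalysed arylation) is the main risk: the enol ester may interfere with zerovalent nickel, or the enantioselectivity may be low. The fallback uses known chemistry, sets out from 22 and 19 and comes back at 23. Boronic acid 19 is treated with KHF2 (MeOH/H2O) to give potassium [3,4-bis(benzyloxy)phenyl]trifluoroborate F4. BF3·OEt2 (MeCN, −20 °C) ionises 22, and F4 adds to the benzopyrylium ion without any metal catalyst to give racemic 2-[3,4-bis(benzyloxy)phenyl]-5,7-bis[(4-methylbenzyl)oxy]-2H-chromen-3-yl 4-(benzyloxy)-3-methoxybenzoate F5. Preparative chiral supercritical-fluid chromatography then separates 23 from (2S)-2-[3,4-bis(benzyloxy)phenyl]-5,7-bis[(4-methylbenzyl)oxy]-2H-chromen-3-yl 4-(benzyloxy)-3-methoxybenzoate F6, which is set aside.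

Step 13 (DDQ oxidation to the acetal) may suffer from over-oxidation or from adducts of the cation with the reduced quinone. The fallback sets out from 21 and comes back at 22. Hydride abstraction with Ph3CBF4 (1.0 equiv, MeCN, 0 °C) and precipitation with Et2O give the isolable salt 3-{[4-(benzyloxy)-3-methoxybenzoyl]oxy}-5,7-bis[(4-methylbenzyl)oxy]chromenylium tetrafluoroborate F3. Stirring F3 in EtOH over solid NaHCO3 at 0 °C gives 22.

Step 4 (gold-catalysed oxidative cyclisation) may give competing hydroarylation on this very electron-rich ring. The fallback sets out from 6 and comes back at 7, and makes that side product on purpose. Without oxidant, (Ph3P)AuNTf2 (2 mol%, CH2Cl2, rt) cyclises 6 by 6-endo hydroarylation to 5,7-bis[(4-methylbenzyl)oxy]-2H-chromene F1. Hydroboration–oxidation (BH3·THF, 0 °C; then NaOH, H2O2) places the oxygen at C3, away from the aryl-bearing C4, and gives racemic 5,7-bis[(4-methylbenzyl)oxy]chroman-3-ol F2. Dess–Martin periodinane (CH2Cl2, rt) oxidises F2 to 7.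

**Further compounds**
F1 | step 4 | 5,7-bis[(4-methylbenzyl)oxy]-2H-chromene | C1=Cc2c(OCc3ccc(C)cc3)cc(OCc3ccc(C)cc3)cc2OC1
F2 | step 4 | rac-5,7-bis[(4-methylbenzyl)oxy]chroman-3-ol | OC1COc2cc(OCc3ccc(C)cc3)cc(OCc3ccc(C)cc3)c2C1
F3 | step 13 | 3-{[4-(benzyloxy)-3-methoxybenzoyl]oxy}-5,7-bis[(4-methylbenzyl)oxy]chromenylium tetrafluoroborate | COc1cc(C(=O)Oc2cc3c(OCc4ccc(C)cc4)cc(OCc4ccc(C)cc4)cc3[o+]c2)ccc1OCc1ccccc1.F[B-](F)(F)F
F4 | step 14 | potassium [3,4-bis(benzyloxy)phenyl]trifluoroborate | [K+].F[B-](F)(F)c1ccc(OCc2ccccc2)c(OCc2ccccc2)c1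
F5 | step 14 | rac-2-[3,4-bis(benzyloxy)phenyl]-5,7-bis[(4-methylbenzyl)oxy]-2H-chromen-3-yl 4-(benzyloxy)-3-methoxybenzoate | COc1cc(C(=O)OC2=Cc3c(OCc4ccc(C)cc4)cc(OCc4ccc(C)cc4)cc3OC2c2ccc(OCc3ccccc3)c(OCc3ccccc3)c2)ccc1OCc1ccccc1
F6 | step 14 | (2S)-2-[3,4-bis(benzyloxy)phenyl]-5,7-bis[(4-methylbenzyl)oxy]-2H-chromen-3-yl 4-(benzyloxy)-3-methoxybenzoate | COc1cc(C(=O)OC2=Cc3c(OCc4ccc(C)cc4)cc(OCc4ccc(C)cc4)cc3O[C@H]2c2ccc(OCc3ccccc3)c(OCc3ccccc3)c2)ccc1OCc1ccccc1
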